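**Retrosynthetic overview**
1. Target 27 ← C10 acetate, C6 anisoate and the C6 carbinol (hydroxyl-directed reduction) from the trans-fused hydroazulen-6-one 21.
2. The strategy rests on the C1–C5 ring-fusion bond (C1 = quaternary C–CH3, C5 = CH) lying next to the oxygenated C6. It is cut back to cis-decalin 20, in which C1 is still bonded to the carbinol carbon (future C6) and C5 carries a mesylate. One 1,2-shift then turns both six-membered rings into the cyclopentane (C1–C5) and the cycloheptene (C5–C10 plus C1).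
3. 20 ← dienone alcohol 14: hydroxyl-directed cis-dihydroxylation of C4a=C5 on the methyl face, capping of the C6 oxygen, C5 mesylation, convex-face reduction of the C1 enone, silylation.
4. 14 ← methyl Wieland–Miescher ketone 7 (C1 masked by reduction, isopropyl 1,2-addition, re-oxidation, Saegusa dehydrogenation) ← 5-methylcyclohexane-1,3-dione, MeI and methyl vinyl ketone.
5. Ring order: the dione ring (later the seven-membered ring), then the annulated ring (later the five-membered ring); both are resized together in the key step.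

Key step: step 14

**Remarks on the chemistry (assumptions)**
- Decalin intermediates are numbered as naphthalenes: C8a = angular C–CH3, C1 = oxygenated carbon next to it, C2=C3(CH3), C4, C4a = fusion carbon that becomes the ketone, C5 = mesylate carbon, C6 = isopropyl carbinol, C7, C8. They map onto the daucane numbering of the hydroazulenes as C8a→C1, C8→C2, C7→C3, C6→C4, C5→C5, C4a→C6, C4→C7, C3→C8, C2→C9, C1→C10. β is the face of the angular methyl.
- L-Proline is assumed to induce the same (8aS) sense with the 5-methyl triketone as with the parent triketone. The C3 methyl epimers are carried as a mixture until step 7, where C3 becomes sp2 (the SMILES of 6, 7, 8, 10, 11 and 12 leave C3 open).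
- In the SMILES of the osmate esters the N→Os bonds are written with formal charges.

**Route**

Step 1
Reactants: 1 5-methylcyclohexane-1,3-dione; 2 iodomethane
Product: 3 2,5-dimethylcyclohexane-1,3-dione
Conditions: MeI, KOH, H2O–dioxane, 60 °C
Reagents that add atoms: iodomethane CI
Why: C-alkylation of the 1,3-dione enolate at the doubly activated C2 (classical methylation of cyclohexane-1,3-diones), with no stereocentre of consequence.

Step 2
Reactants: 3 2,5-dimethylcyclohexane-1,3-dione; 4 methyl vinyl ketone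
Product: 5 2,5-dimethyl-2-(3-oxobutyl)cyclohexane-1,3-dione (cis/trans mixture, both achiral)
Conditions: MVK, H2O, AcOH (cat.), hydroquinone (cat.), 75 °C
Reagents that add atoms: methyl vinyl ketone CC(=O)C=C
Why: Michael addition of the 2-methyl-1,3-dione to the enone creates the quaternary carbon that becomes the angular C–CH3, and both achiral diastereomers are used together.

Step 3
Reactants: 5 2,5-dimethyl-2-(3-oxobutyl)cyclohexane-1,3-dione
Product: 7 (8aS)-3,8a-dimethyl-3,4,8,8a-tetrahydronaphthalene-1,6(2H,7H)-dione (both C3 epimers), via cis-fused bicyclic ketol 6 (not isolated)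
Conditions: L-proline (30 mol%), DMSO, rt
Reagents that add atoms: none
Why: Hajos–Parrish–Eder–Sauer–Wiechert aldol condensation, in which the proline enamine of the side-chain ketone adds to one of the two enantiotopic ring carbonyls and should set C8a as (S) by analogy with the parent Wieland–Miescher ketone, the ketol dehydrating in situ.

Step 4
Reactants: 7 (8aS)-3,8a-dimethyl-3,4,8,8a-tetrahydronaphthalene-1,6(2H,7H)-dione
Product: 8 1β-hydroxy-3,8aβ-dimethyl-1,2,3,4,8,8a-hexahydronaphthalen-6(7H)-one
Conditions: NaBH4 (0.3 equiv), EtOH, −10 °C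
Reagents that add atoms: none
Why: Chemoselective borohydride reduction of the saturated C1 ketone beside the less electrophilic enone (standard for Wieland–Miescher ketones), hydride entering anti to the angular methyl; the carbinol only masks C1 and is re-oxidised in step 6.

Step 5
Reactants: 8 1β-hydroxy-3,8aβ-dimethyl-1,2,3,4,8,8a-hexahydronaphthalen-6(7H)-one; 9 isopropylmagnesium chloride
Product: 10 6α-isopropyl-3,8aβ-dimethyl-1,2,3,4,6,7,8,8a-octahydronaphthalene-1β,6β-diol
Conditions: i-PrMgCl (3.5 equiv), CeCl3 (dried), THF, −78 → 0 °C; aq. NH4Cl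
Reagents that add atoms: isopropylmagnesium chloride CC(C)[Mg]Cl
Why: Organocerium (Imamoto) 1,2-addition to the enone, one equivalent being consumed by the hydroxyl; axial attack on the α-face, anti to the angular methyl, should place isopropyl α and the tertiary hydroxyl β, and the minor C6 epimer is best removed after step 7 once the C3 epimers have converged.

Step 6
Reactants: 10 6α-isopropyl-3,8aβ-dimethyl-1,2,3,4,6,7,8,8a-octahydronaphthalene-1β,6β-diol
Product: 11 6β-hydroxy-6α-isopropyl-3,8aβ-dimethyl-3,4,6,7,8,8a-hexahydronaphthalen-1(2H)-one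
Conditions: Dess–Martin periodinane, NaHCO3, CH2Cl2, 0 °C → rt
Reagents that add atoms: none
Why: Dess–Martin oxidation converts only the secondary alcohol, the tertiary allylic alcohol being inert under buffered, chromium-free conditions.

Step 7
Reactants: 11 6β-hydroxy-6α-isopropyl-3,8aβ-dimethyl-3,4,6,7,8,8a-hexahydronaphthalen-1(2H)-one
Product: 14 6β-hydroxy-6α-isopropyl-3,8aβ-dimethyl-6,7,8,8a-tetrahydronaphthalen-1(4H)-one, via bis-silyl enol ether 12 (not isolated), via O-TMS dienone 13 (not isolated)
Conditions: LDA (2.3 equiv), TMSCl, THF, −78 °C; Pd(OAc)2 (1.1 equiv), MeCN, rt; then aq. citric acid, MeOH, 0 °C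
Reagents that add atoms: none
Why: Saegusa–Ito dehydrogenation, in which the ketone can enolise only toward C2 (C8a is quaternary) and β-hydride elimination toward C3 gives the C2=C3 enone and removes the C3 stereocentre, the tertiary O-TMS group formed alongside being cleaved in the mild acidic work-up.

Step 8
Reactants: 14 6β-hydroxy-6α-isopropyl-3,8aβ-dimethyl-6,7,8,8a-tetrahydronaphthalen-1(4H)-one
Product: 15 osmium(VI) glycolate–TMEDA complex of the 4aβ,5β-diol (6β-OH free, C1 enone, cis-fused)
Conditions: OsO4 (1.05 equiv), TMEDA (1.1 equiv), CH2Cl2, −78 °C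
Reagents that add atoms: osmium tetroxide O=[Os](=O)(=O)=O; TMEDA CN(C)CCN(C)C
Why: Donohoe hydrogen-bond-directed dihydroxylation, in which the pseudoaxial C6 hydroxyl binds the OsO4·TMEDA complex and delivers it to the β-face of the electron-rich C4a=C5 bond (the enone alkene is inert), setting C4a and C5 with both oxygens cis to the C6 hydroxyl and the angular methyl and making the ring fusion cis.

Step 9
Reactants: 15 osmium(VI) glycolate–TMEDA complex of the 4aβ,5β-diol
Product: 16 6-O-triethylsilyl ether of osmate ester 15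
Conditions: TESOTf, 2,6-lutidine, CH2Cl2, −78 → 0 °C
Reagents that add atoms: triethylsilyl triflate CC[Si](CC)(CC)OS(=O)(=O)C(F)(F)F
Why: Silyl triflate etherification of the only free hydroxyl while the chelated Os(VI) glycolate, a robust chromatography-stable complex, keeps the two new oxygens masked, so the C6 oxygen is differentiated without any selectivity issue.

Step 10
Reactants: 16 6-O-triethylsilyl osmate ester
Product: 17 4aβ,5β-dihydroxy-6α-isopropyl-3,8aβ-dimethyl-6β-(triethylsilyloxy)-4a,5,6,7,8,8a-hexahydronaphthalen-1(4H)-one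
Conditions: ethylenediamine (excess), CH2Cl2, rt; aq. work-up
Reagents that add atoms: none
Why: Ligand exchange with ethylenediamine releases the diol from the osmate ester under neutral conditions that should spare the silyl ether and the β-hydroxy enone.

Step 11
Reactants: 17 4aβ,5β-dihydroxy-6α-isopropyl-3,8aβ-dimethyl-6β-(triethylsilyloxy)-4a,5,6,7,8,8a-hexahydronaphthalen-1(4H)-one
Product: 18 4aβ-hydroxy-6α-isopropyl-5β-(mesyloxy)-3,8aβ-dimethyl-6β-(triethylsilyloxy)-4a,5,6,7,8,8a-hexahydronaphthalen-1(4H)-one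
Conditions: MsCl, Et3N, CH2Cl2, −20 → 0 °C
Reagents that add atoms: methanesulfonyl chloride CS(Cl)(=O)=O
Why: Sulfonylation via sulfene takes place at the only secondary hydroxyl, the tertiary fusion hydroxyl being unreactive.

Step 12
Reactants: 18 4aβ-hydroxy-5β-mesyloxy enone
Product: 19 6α-isopropyl-5β-(mesyloxy)-3,8aβ-dimethyl-6β-(triethylsilyloxy)-1,4,4a,5,6,7,8,8a-octahydronaphthalene-1α,4aβ-diol
Conditions: NaBH4, CeCl3·7H2O, MeOH–THF, −78 → −30 °C
Reagents that add atoms: none
Why: Luche 1,2-reduction of the enone, in which the α-face of C1 is blocked by the axial C5 of the other ring of the cis-decalin, so hydride should enter from the convex β-face and give the 1α-alcohol, trans to the angular methyl.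

Step 13
Reactants: 19 1α,4aβ-diol 5β-mesylate
Product: 20 1α-(tert-butyldimethylsilyloxy)-6α-isopropyl-5β-(mesyloxy)-3,8aβ-dimethyl-6β-(triethylsilyloxy)-1,4,4a,5,6,7,8,8a-octahydronaphthalen-4aβ-ol
Conditions: TBSOTf (1.2 equiv), 2,6-lutidine, CH2Cl2, −78 → −20 °C
Reagents that add atoms: tert-butyldimethylsilyl triflate CC(C)(C)[Si](C)(C)OS(=O)(=O)C(F)(F)F
Why: Silylation of the secondary allylic alcohol, the hindered tertiary fusion hydroxyl staying free at low temperature with a small excess of reagent.

Step 14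
Reactants: 20 cis-decalin 4aβ-ol 5β-mesylate (1α-OTBS, 6β-OTES)
Product: 21 10α-(tert-butyldimethylsilyloxy)-4β-(triethylsilyloxy)dauc-8-en-6-one (1β-CH3, 5α-H, trans-fused hydroazulenone)
Conditions: Et3Al (3 equiv), CH2Cl2, −78 → 0 °C; aq. Rochelle salt
Reagents that add atoms: none
Why: Et3Al converts the free tertiary fusion hydroxyl into an aluminium alkoxide and activates the mesylate, and the C4a–C8a bond, antiperiplanar to the equatorial C5–OMs bond in the preferred chair of the oxygenated ring (isopropyl equatorial), migrates from C4a to C5 as the alkoxide collapses to the ketone. The closest known reaction type is the organoaluminium-promoted pinacol-type (semipinacol) rearrangement of β-mesyloxy alcohols, and the same ring change is known for decalin cis-diol monosulfonates giving hydroazulenones. No ring is closed by cyclisation: the single 1,2-shift contracts the oxygenated six-membered ring to the cyclopentane (C1–C5) and expands the other ring to the cycloheptenone in one event. The only new stereocentre, C5, is set by inversion at the migration terminus, which puts H5 α and trans to the C1 methyl, while the migrating quaternary carbon keeps its configuration. The step needs C8a to migrate rather than C7 on the other side of the mesylate; this is secured because only the fusion oxygen carries the metal alkoxide, the C6 oxygen being capped as a triethylsilyl ether, and the non-basic medium should prevent silyl transfer, C5 epimerisation and β-elimination of the C4 oxygen in the product.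

Step 15
Reactants: 21 10α-(tert-butyldimethylsilyloxy)-4β-(triethylsilyloxy)dauc-8-en-6-one
Product: 22 10α-(tert-butyldimethylsilyloxy)-4β-hydroxydauc-8-en-6-one
Conditions: PPTS (cat.), MeOH–CH2Cl2, 0 °C → rt
Reagents that add atoms: none
Why: Acid-catalysed methanolysis should remove the triethylsilyl ether much faster than the neopentyl secondary TBS ether.

Step 16
Reactants: 22 10α-(tert-butyldimethylsilyloxy)-4β-hydroxydauc-8-en-6-one
Product: 23 10α-(tert-butyldimethylsilyloxy)dauc-8-ene-4β,6α-diol
Conditions: Me4NBH(OAc)3, MeCN–AcOH (1:1), −30 → −20 °C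
Reagents that add atoms: none
Why: Evans–Saksena hydroxyl-directed reduction, in which the C4 hydroxyl exchanges onto boron and delivers hydride through a chair transition state to the β-face of the ketone, giving the 4,6-anti diol with the new C6 hydroxyl α.

Step 17
Reactants: 23 10α-(tert-butyldimethylsilyloxy)dauc-8-ene-4β,6α-diol; 24 4-methoxybenzoyl chloride
Product: 25 10α-(tert-butyldimethylsilyloxy)-6α-(4-methoxybenzoyloxy)dauc-8-en-4β-ol
Conditions: 4-MeOC6H4COCl, Et3N, DMAP (cat.), CH2Cl2, rt
Reagents that add atoms: 4-methoxybenzoyl chloride COc1ccc(C(Cl)=O)cc1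
Why: DMAP-catalysed acylation of the secondary C6 hydroxyl, the tertiary C4 hydroxyl not being acylated.

Step 18
Reactants: 25 10α-(tert-butyldimethylsilyloxy)-6α-(4-methoxybenzoyloxy)dauc-8-en-4β-ol
Product: 26 6α-(4-methoxybenzoyloxy)dauc-8-ene-4β,10α-diol
Conditions: HF·pyridine, THF, 0 °C → rt
Reagents that add atoms: none
Why: Fluoride cleavage of the silyl ether under mildly acidic conditions that leave the aryl ester in place and avoid acyl migration.

Step 19
Reactants: 26 6α-(4-methoxybenzoyloxy)dauc-8-ene-4β,10α-diol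
Product: 27 10α-acetoxy-6α-(4-methoxybenzoyloxy)dauc-8-en-4β-ol (target)
Conditions: Ac2O, pyridine, DMAP (cat.), CH2Cl2, rt
Reagents that add atoms: acetic anhydride CC(=O)OC(C)=O
Why: DMAP-catalysed acetylation of the secondary allylic hydroxyl, the tertiary C4 hydroxyl being left free.

**Compound list**
1 | 5-methylcyclohexane-1,3-dione | CC1CC(=O)CC(=O)C1 | starting material
2 | iodomethane | CI | starting material
3 | 2,5-dimethylcyclohexane-1,3-dione | CC1CC(=O)C(C)C(=O)C1 | intermediate
4 | methyl vinyl ketone | CC(=O)C=C | starting material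
5 | 2,5-dimethyl-2-(3-oxobutyl)cyclohexane-1,3-dione (cis/trans mixture) | CC(=O)CCC1(C)C(=O)CC(C)CC1=O | intermediate
6 | cis-fused ketol, 4aβ-hydroxy-3,8aβ-dimethyloctahydronaphthalene-1,6-dione (C3 epimers) | O[C@]12CC(C)CC(=O)[C@@]1(C)CCC(=O)C2 | intermediate (not isolated)
7 | (8aS)-3,8a-dimethyl-3,4,8,8a-tetrahydronaphthalene-1,6(2H,7H)-dione (C3 epimers) | O=C1C=C2CC(C)CC(=O)[C@@]2(C)CC1 | intermediate
8 | 1β-hydroxy-3,8aβ-dimethyl-1,2,3,4,8,8a-hexahydronaphthalen-6(7H)-one (C3 epimers) | O=C1C=C2CC(C)C[C@H](O)[C@@]2(C)CC1 | intermediate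
9 | isopropylmagnesium chloride | CC(C)[Mg]Cl | starting material
10 | 6α-isopropyl-3,8aβ-dimethyl-1,2,3,4,6,7,8,8a-octahydronaphthalene-1β,6β-diol (C3 epimers) | C1=C2CC(C)C[C@H](O)[C@@]2(C)CC[C@@]1(O)C(C)C | intermediate
11 | 6β-hydroxy-6α-isopropyl-3,8aβ-dimethyl-3,4,6,7,8,8a-hexahydronaphthalen-1(2H)-one (C3 epimers) | C1=C2CC(C)CC(=O)[C@@]2(C)CC[C@@]1(O)C(C)C | intermediate
12 | 6α-isopropyl-3,8aβ-dimethyl-1,6β-bis(trimethylsilyloxy)-3,4,6,7,8,8a-hexahydronaphthalene (C3 epimers) | C1=C2CC(C)C=C(O[Si](C)(C)C)[C@@]2(C)CC[C@@]1(O[Si](C)(C)C)C(C)C | intermediate (not isolated)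
13 | 6α-isopropyl-3,8aβ-dimethyl-6β-(trimethylsilyloxy)-6,7,8,8a-tetrahydronaphthalen-1(4H)-one | C1=C2CC(C)=CC(=O)[C@@]2(C)CC[C@@]1(O[Si](C)(C)C)C(C)C | intermediate (not isolated)
14 | 6β-hydroxy-6α-isopropyl-3,8aβ-dimethyl-6,7,8,8a-tetrahydronaphthalen-1(4H)-one | C1=C2CC(C)=CC(=O)[C@@]2(C)CC[C@@]1(O)C(C)C | intermediate
15 | osmium(VI) glycolate–TMEDA complex bound through O4a and O5 of the 4aβ,5β,6β-triol enone | O1[C@]23CC(C)=CC(=O)[C@@]2(C)CC[C@@](O)(C(C)C)[C@@H]3O[Os-2]14(=O)(=O)[N+](C)(C)CC[N+]4(C)C | intermediate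
16 | 6-O-triethylsilyl ether of osmate ester 15 | O1[C@]23CC(C)=CC(=O)[C@@]2(C)CC[C@@](O[Si](CC)(CC)CC)(C(C)C)[C@@H]3O[Os-2]14(=O)(=O)[N+](C)(C)CC[N+]4(C)C | intermediate
17 | 4aβ,5β-dihydroxy-6α-isopropyl-3,8aβ-dimethyl-6β-(triethylsilyloxy)-4a,5,6,7,8,8a-hexahydronaphthalen-1(4H)-one | O[C@]12CC(C)=CC(=O)[C@@]1(C)CC[C@@](O[Si](CC)(CC)CC)(C(C)C)[C@@H]2O | intermediate
18 | 4aβ-hydroxy-6α-isopropyl-5β-(mesyloxy)-3,8aβ-dimethyl-6β-(triethylsilyloxy)-4a,5,6,7,8,8a-hexahydronaphthalen-1(4H)-one | O[C@]12CC(C)=CC(=O)[C@@]1(C)CC[C@@](O[Si](CC)(CC)CC)(C(C)C)[C@@H]2OS(C)(=O)=O | intermediate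
19 | 6α-isopropyl-5β-(mesyloxy)-3,8aβ-dimethyl-6β-(triethylsilyloxy)-1,4,4a,5,6,7,8,8a-octahydronaphthalene-1α,4aβ-diol | O[C@]12CC(C)=C[C@@H](O)[C@@]1(C)CC[C@@](O[Si](CC)(CC)CC)(C(C)C)[C@@H]2OS(C)(=O)=O | intermediate
20 | 1α-(tert-butyldimethylsilyloxy)-6α-isopropyl-5β-(mesyloxy)-3,8aβ-dimethyl-6β-(triethylsilyloxy)-1,4,4a,5,6,7,8,8a-octahydronaphthalen-4aβ-ol (key-step precursor) | O[C@]12CC(C)=C[C@@H](O[Si](C)(C)C(C)(C)C)[C@@]1(C)CC[C@@](O[Si](CC)(CC)CC)(C(C)C)[C@@H]2OS(C)(=O)=O | intermediate
21 | 10α-(tert-butyldimethylsilyloxy)-4β-(triethylsilyloxy)dauc-8-en-6-one (key-step product) | O=C1CC(C)=C[C@@H](O[Si](C)(C)C(C)(C)C)[C@@]2(C)CC[C@@](O[Si](CC)(CC)CC)(C(C)C)[C@H]12 | intermediate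
22 | 10α-(tert-butyldimethylsilyloxy)-4β-hydroxydauc-8-en-6-one | O=C1CC(C)=C[C@@H](O[Si](C)(C)C(C)(C)C)[C@@]2(C)CC[C@@](O)(C(C)C)[C@H]12 | intermediate
23 | 10α-(tert-butyldimethylsilyloxy)dauc-8-ene-4β,6α-diol | O[C@H]1CC(C)=C[C@@H](O[Si](C)(C)C(C)(C)C)[C@@]2(C)CC[C@@](O)(C(C)C)[C@H]12 | intermediate
24 | 4-methoxybenzoyl chloride | COc1ccc(C(Cl)=O)cc1 | starting material
25 | 10α-(tert-butyldimethylsilyloxy)-6α-(4-methoxybenzoyloxy)dauc-8-en-4β-ol | COc1ccc(C(=O)O[C@H]2CC(C)=C[C@@H](O[Si](C)(C)C(C)(C)C)[C@@]3(C)CC[C@@](O)(C(C)C)[C@H]23)cc1 | intermediate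
26 | 6α-(4-methoxybenzoyloxy)dauc-8-ene-4β,10α-diol | COc1ccc(C(=O)O[C@H]2CC(C)=C[C@@H](O)[C@@]3(C)CC[C@@](O)(C(C)C)[C@H]23)cc1 | intermediate
27 | 10α-acetoxy-6α-(4-methoxybenzoyloxy)dauc-8-en-4β-ol (CNP0256979.2) | COc1ccc(C(=O)O[C@H]2CC(C)=C[C@@H](OC(C)=O)[C@@]3(C)CC[C@@](O)(C(C)C)[C@H]23)cc1 | target

**Step count**
Total: 19 steps. Longest linear sequence: 19 steps (from 1 to 27).

**Steps most likely to fail**

Step 8. Hydrogen-bond delivery may not override the axial angular methyl, so that osmylation occurs slowly or from the α-face (poor facial selectivity). The fallback is a Woodward cis-hydroxylation, which places the diol on the face opposite to the first-formed iodonium ion. It sets out from dienone alcohol 14, which is silylated (TESOTf, 2,6-lutidine) to the 6-O-triethylsilyl dienone F1. Treatment with I2 and AgOAc in wet AcOH should give the cis-hydroxy acetate F2 through the β-acetoxonium ion. Mild methanolysis (K2CO3, MeOH, 0 °C) then returns to the route at diol 17.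

Step 9. The hydroxyl next to the osmium centre is crowded, so silylation may stall, or the silyl triflate may attack the glycolate (loss of the diol mask). The fallback sets out from osmate ester 15, which is cleaved with ethylenediamine to the enone triol F3. MsCl/Et3N sulfonylates its only secondary hydroxyl to give the triol 5-mesylate F4. One equivalent of TESOTf with 2,6-lutidine at −78 °C should then silylate the C6 tertiary hydroxyl, which is more accessible than the fusion hydroxyl flanked by the quaternary C8a. This returns to the route at mesylate 18.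

Step 14. Metalation of the fusion hydroxyl may be blocked by the syn-axial silyloxy group, so that the mesylate ionises slowly and eliminates on warming (stalled or diverted 1,2-shift). The fallback sets out from 20, from which the triethylsilyl group is removed first (PPTS, MeOH) to give the silyl-free diol mesylate F5. Et3Al in CH2Cl2 at −78 → 0 °C then forms the chelated aluminium dialkoxide, and the shift relies on the higher migratory aptitude of the fully substituted C8a over the C7 methylene. This returns to the route at hydroxy ketone 22 and saves step 15.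

**Further compounds**
F1 | step 8 | 6α-isopropyl-3,8aβ-dimethyl-6β-(triethylsilyloxy)-6,7,8,8a-tetrahydronaphthalen-1(4H)-one | C1=C2CC(C)=CC(=O)[C@@]2(C)CC[C@@]1(O[Si](CC)(CC)CC)C(C)C
F2 | step 8 | 5β-acetoxy-4aβ-hydroxy-6α-isopropyl-3,8aβ-dimethyl-6β-(triethylsilyloxy)-4a,5,6,7,8,8a-hexahydronaphthalen-1(4H)-one | O[C@]12CC(C)=CC(=O)[C@@]1(C)CC[C@@](O[Si](CC)(CC)CC)(C(C)C)[C@@H]2OC(C)=O
F3 | step 9 | 4aβ,5β,6β-trihydroxy-6α-isopropyl-3,8aβ-dimethyl-4a,5,6,7,8,8a-hexahydronaphthalen-1(4H)-one | O[C@]12CC(C)=CC(=O)[C@@]1(C)CC[C@@](O)(C(C)C)[C@@H]2O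
F4 | step 9 | 4aβ,6β-dihydroxy-6α-isopropyl-5β-(mesyloxy)-3,8aβ-dimethyl-4a,5,6,7,8,8a-hexahydronaphthalen-1(4H)-one | O[C@]12CC(C)=CC(=O)[C@@]1(C)CC[C@@](O)(C(C)C)[C@@H]2OS(C)(=O)=O
F5 | step 14 | 1α-(tert-butyldimethylsilyloxy)-6α-isopropyl-5β-(mesyloxy)-3,8aβ-dimethyl-1,4,4a,5,6,7,8,8a-octahydronaphthalene-4aβ,6β-diol | O[C@]12CC(C)=C[C@@H](O[Si](C)(C)C(C)(C)C)[C@@]1(C)CC[C@@](O)(C(C)C)[C@@H]2OS(C)(=O)=O
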